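**Retrosynthetic overview**
- The strategy rests on the acyclic chain C1(OH)–C2H2–C3H(C4H3) that joins the two 2,4,5-trimethoxyphenyl rings. C2–C3–C4 is the three-carbon unit of propadiene, C1 is the formyl carbon of 2,4,5-trimethoxybenzaldehyde, and the aryl group on C3 comes from an aryl iodide.
- Target ⇒ (R)-1,3-bis(2,4,5-trimethoxyphenyl)but-3-en-1-ol by asymmetric hydrogenation of the C3=C4 alkene (sets C3 as S).
- That alkenol ⇒ 1-iodo-2,4,5-trimethoxybenzene + propadiene + bis(pinacolato)diboron + 2,4,5-trimethoxybenzaldehyde. The aryl–C3 bond comes from palladium arylboration of the allene, the C1–C2 bond from chiral phosphoric acid allylboration (sets C1 as R).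
- The aryl iodide ⇒ 1,2,4-trimethoxybenzene by iodination. No ring is formed anywhere in the route; both benzene rings are bought.

Key step: step 2

Assumption: (R)-TRIP is taken to direct the allyl group to the Re face of the aldehyde, as it does for simple aryl aldehydes, and the hydrogenation ligand is taken as the antipode that gives (S)-2-arylbutanes from 2-aryl-1-butenes (same CIP ranking aryl > CH2R > CH3 at C3); in either case the mirror-image catalyst is equally available.

**Step 1**
Reactants: 1 1,2,4-trimethoxybenzene
Product: 2 1-iodo-2,4,5-trimethoxybenzene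
Conditions: NIS (1.05 equiv), CF3CO2H (cat.), MeCN, 0 °C → rt, dark
Reagents that add atoms: N-iodosuccinimide, O=C1CCC(=O)N1I
Why: Electrophilic aromatic iodination: C5 of 1 is para to one methoxy group, ortho to another and unhindered, whereas C3 is flanked by two methoxy groups and C6 is activated by only one, so mono-iodination at C5 is expected.

**Step 2**
Reactants: 2 1-iodo-2,4,5-trimethoxybenzene; 3 propadiene; 4 bis(pinacolato)diboron; 5 2,4,5-trimethoxybenzaldehyde
Product: 8 (R)-1,3-bis(2,4,5-trimethoxyphenyl)but-3-en-1-ol, via 2-arylallyl pinacolboronate 6 (not isolated), via homoallylic pinacol borate 7 (not isolated)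
Conditions: (a) 2 (1.3 equiv), 4 (1.4 equiv), 3 (1 atm, balloon), Pd2(dba)3 (2.5 mol %), P(2-furyl)3 (10 mol %), KOAc (1.5 equiv, anhydrous), toluene, 50 °C; (b) Ar purge, filtration from salts under Ar, then 5 (1.0 equiv), (R)-TRIP [(R)-3,3′-bis(2,4,6-triisopropylphenyl)-1,1′-binaphthyl-2,2′-diyl hydrogen phosphate] (5 mol %), toluene, −30 °C; aq. NaHCO3
Reagents that add atoms: none
Why: Oxidative addition of zerovalent palladium to the C–I bond of 2 and insertion of 3 at its central carbon give a symmetrical 2-aryl-π-allylpalladium species (aryl–C3 bond), which after iodide/acetate exchange transmetalates with 4 and reductively eliminates to 2-arylallylboronate 6; acetate also ties up the boron co-product as AcO–Bpin so that no iodoborane is left to start diboration of the allene. In the second stage 6 adds to 5 through a closed six-membered chair transition state to form the C1–C2 bond and borate 7, which the work-up hydrolyses to 8; the product holds no ring beyond the two arene rings, so no ring closure is involved. The closest known reaction types are the palladium-catalysed three-component carbopalladation/borylation of allenes with aryl iodides and diboron and the chiral phosphoric acid-catalysed allylboration of aryl aldehydes with allyl pinacolboronates, and the passing of a palladium-made allylboronate directly into such an allylboration is known for diene-derived boronates. C1 is set by catalyst control: the phosphoric acid OH binds the pseudo-axial boronate oxygen and the P=O oxygen binds the formyl hydrogen, and the 2,4,6-triisopropylphenyl walls of (R)-TRIP should leave only the Re face of 5 open, giving R. The step needs carbopalladation of the allene to outrun direct borylation of 2, and borylation of the π-allyl to outrun allyl–allyl and Suzuki coupling with 6; the excess of 3 and 4, the weak anhydrous acetate base and the moderate temperature should secure this, and regiochemistry is no issue because both π-allyl termini are equivalent CH2 groups. The racemic background addition is kept slow by the low temperature and by the lower reactivity of the 2-substituted boronate, and the salts are filtered off first so that residual acetate cannot neutralise the acid catalyst.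

**Step 3**
Reactants: 8 (R)-1,3-bis(2,4,5-trimethoxyphenyl)but-3-en-1-ol
Product: 9 (1R,3S)-1,3-bis(2,4,5-trimethoxyphenyl)butan-1-ol
Conditions: H2 (1 bar), [Ir(cod)(N,P)]BArF (1 mol %; N,P = threonine-derived phosphinite–oxazoline ligand, antipode as stated above; BArF = B[3,5-(CF3)2C6H3]4), CH2Cl2, rt
Reagents that add atoms: none
Why: Iridium N,P-catalysed asymmetric hydrogenation of a 2-aryl-1-alkene, in which the chiral ligand pocket selects the alkene face (catalyst control) so that hydrogen is delivered to give S at C3, the low hydrogen pressure favours selectivity for terminal alkenes, the free hydroxyl is tolerated and C1 is untouched.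

**Compound list**
1 | 1,2,4-trimethoxybenzene | COc1ccc(OC)c(OC)c1 | starting material
2 | 1-iodo-2,4,5-trimethoxybenzene | COc1cc(OC)c(I)cc1OC | intermediate
3 | propadiene (allene) | C=C=C | starting material
4 | bis(pinacolato)diboron | CC1(C)OB(OC1(C)C)B1OC(C)(C)C(C)(C)O1 | starting material
5 | 2,4,5-trimethoxybenzaldehyde | COc1cc(OC)c(C=O)cc1OC | starting material
6 | 4,4,5,5-tetramethyl-2-[2-(2,4,5-trimethoxyphenyl)prop-2-en-1-yl]-1,3,2-dioxaborolane | COc1cc(OC)c(C(=C)CB2OC(C)(C)C(C)(C)O2)cc1OC | intermediate (not isolated)
7 | 2-{[(1R)-1,3-bis(2,4,5-trimethoxyphenyl)but-3-en-1-yl]oxy}-4,4,5,5-tetramethyl-1,3,2-dioxaborolane | COc1cc(OC)c([C@H](OB3OC(C)(C)C(C)(C)O3)CC(=C)c2cc(OC)c(OC)cc2OC)cc1OC | intermediate (not isolated)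
8 | (R)-1,3-bis(2,4,5-trimethoxyphenyl)but-3-en-1-ol | COc1cc(OC)c([C@H](O)CC(=C)c2cc(OC)c(OC)cc2OC)cc1OC | intermediate
9 | (1R,3S)-1,3-bis(2,4,5-trimethoxyphenyl)butan-1-ol | COc1cc(OC)c([C@H](O)C[C@H](C)c2cc(OC)c(OC)cc2OC)cc1OC | target

Total step count: 3
Longest linear sequence: 3 steps (1 → 2 → 8 → 9)

**Steps most likely to fail**

1. Step 2 (key step). The arylpalladium or π-allylpalladium intermediates may be diverted: direct borylation of the aryl iodide, diboration or oligomerisation of the allene, allyl–allyl or Suzuki coupling of the boronate. In the second stage the allyl transfer to the electron-rich, ortho-substituted aldehyde may be slow, so that uncatalysed or boron-Lewis-acid-catalysed background addition erodes the facial selectivity. The fallback sets out from 5 and returns at 8. The C1–C2 bond and C1 are made first by asymmetric 2-bromoallylation of 5 with the chiral B-(2-bromoallyl)-1,3,2-diazaborolidine prepared from N,N′-ditosyl-1,2-diphenylethane-1,2-diamine, BBr3 and (2-bromoallyl)tributylstannane (CH2Cl2, −78 °C; controller antipode chosen for R). This should give (R)-3-bromo-1-(2,4,5-trimethoxyphenyl)but-3-en-1-ol F1. Suzuki–Miyaura coupling of the vinyl bromide with commercial 2,4,5-trimethoxyphenylboronic acid (Pd(PPh3)4, K2CO3, dioxane/H2O, 80 °C) then forms the aryl–C3 bond and should give 8.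

2. Step 3. The terminal alkene may be discriminated poorly (the ortho-methoxy group twists the aryl ring out of the alkene plane), the double bond may migrate before reduction, or the acidic iridium hydride may ionise the electron-rich benzylic alcohol with loss of configuration at C1. The fallback sets out from 8 and returns at 9. Oxidation of 8 with MnO2 (CH2Cl2) should give 1,3-bis(2,4,5-trimethoxyphenyl)but-3-en-1-one F2, which DBU isomerises into conjugation to (E)-1,3-bis(2,4,5-trimethoxyphenyl)but-2-en-1-one F3. Asymmetric hydrogenation of this trisubstituted enone ([Ir(cod)(PHOX)]BArF, PHOX = chiral 4-tert-butyl-2-(2-diphenylphosphinophenyl)oxazoline, antipode chosen for S; H2, CH2Cl2) should give (S)-1,3-bis(2,4,5-trimethoxyphenyl)butan-1-one F4; trisubstituted enones are the substrate class on which these catalysts are most reliable, and the ketone is not acid-labile. Corey–Bakshi–Shibata reduction with the (S)-methyl oxazaborolidine and BH3·SMe2 (THF, −20 °C) then resets C1 as R and should give 9.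

3. Step 1. Over-iodination or oxidation of the very electron-rich ring (demethylative quinone formation) may leave a product contaminated by material that is hard to remove. The fallback sets out from 1 and returns at 2. Bromination of 1 with NBS (MeCN, 0 °C) is expected to be cleanly selective for the same position and to give 1-bromo-2,4,5-trimethoxybenzene F5. Bromine–lithium exchange (n-BuLi, THF, −78 °C) to (2,4,5-trimethoxyphenyl)lithium F6 and quenching with iodine should give 2.

**Further compounds**
F1 | step 2 | (R)-3-bromo-1-(2,4,5-trimethoxyphenyl)but-3-en-1-ol | COc1cc(OC)c([C@H](O)CC(Br)=C)cc1OC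
F2 | step 3 | 1,3-bis(2,4,5-trimethoxyphenyl)but-3-en-1-one | COc1cc(OC)c(C(=O)CC(=C)c2cc(OC)c(OC)cc2OC)cc1OC
F3 | step 3 | (E)-1,3-bis(2,4,5-trimethoxyphenyl)but-2-en-1-one | COc1cc(OC)c(C(=O)/C=C(\C)c2cc(OC)c(OC)cc2OC)cc1OC
F4 | step 3 | (S)-1,3-bis(2,4,5-trimethoxyphenyl)butan-1-one | COc1cc(OC)c(C(=O)C[C@H](C)c2cc(OC)c(OC)cc2OC)cc1OC
F5 | step 1 | 1-bromo-2,4,5-trimethoxybenzene | COc1cc(OC)c(Br)cc1OC
F6 | step 1 | (2,4,5-trimethoxyphenyl)lithium | [Li]c1cc(OC)c(OC)cc1OC
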